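**Retrosynthetic overview**
1. Target 24 ⇐ β‑hydroxy ketone 22 by alkyne saturation, acid β‑elimination of the C9 alcohol and loss of both silyl groups; the C7 ketone of 22 comes from the isopropenyl group of 19 (ozonolysis, radical C–C scission).
2. 19 ⇐ C9–C11 bond: acetylide of the trans‑fused alkyne 17 added to the cis‑fused ketone 9. Both halves come from the same ketone 9.
3. 17 ⇐ 9: the isopropenyl group is excised with desaturation (enone 11), dehydrogenation to dienone 12 erases C5, hydrogenation resets it trans (14); the C9 ketone becomes ethynyl by one‑carbon homologation.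
4. 9 ⇐ Diels–Alder reaction of trans‑6‑methylcarvone 3 (ring B, from (S)‑carvone) with silyloxydiene 5: it builds ring A and sets C5 and C10; C3 follows by hydride reduction.
5. Ring order: ring B is bought, ring A is closed by the cycloaddition, no ring is formed afterwards.

Assumption: 4‑methylpent‑1‑en‑3‑one is purchasable; each decalin carries drimane numbers C1–C10 (C11/C12 = linker carbons on C9/C9' of the trans half, β = face of the angular C10 methyl), and where an epimer mixture is harmless (C8 in 3–10, C9 carbinol in 19–23, C7 in 21, peroxy carbon in 10 and 20) the expected major isomer or an undefined centre is written.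

Step 1
Reactants: 1 (S)-(+)-carvone
Product: 3 trans-6-methylcarvone, via lithium dienolate 2 (not isolated)
Conditions: LiN(i-Pr)2 (1.05 equiv), THF, −78 °C; MeI, −78 → 0 °C
Reagents that add atoms: iodomethane, CI
Why: Kinetic α'-deprotonation gives the cross-conjugated dienolate, which is C-methylated mainly anti to the neighbouring isopropenyl group (enolate alkylation); the epimer ratio at this carbon (later C8) is immaterial because it equilibrates in step 3 and ends sp2 or thermodynamically set.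

Step 2
Reactants: 4 4-methylpent-1-en-3-one
Product: 5 3-(tert-butyldimethylsilyloxy)-4-methylpenta-1,3-diene
Conditions: TBSOTf (1.1 equiv), Et3N (1.5 equiv), Et2O, 0 °C
Reagents that add atoms: tert-butyldimethylsilyl trifluoromethanesulfonate, CC(C)(C)[Si](C)(C)OS(=O)(=O)C(F)(F)F
Why: Soft enolisation and O-silylation; only the isopropyl methine is enolisable, so a single 2-silyloxydiene forms and no stereocentre is created.

Step 3
Reactants: 3 trans-6-methylcarvone; 5 3-(tert-butyldimethylsilyloxy)-4-methylpenta-1,3-diene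
Product: 7 cis-fused 3,9-diketone, via cycloadduct silyl enol ether 6 (not isolated)
Conditions: EtAlCl2 (0.5 equiv), toluene, −20 °C → rt; then 1 M HCl, THF, rt
Reagents that add atoms: none
Why: Lewis-acid-promoted Diels–Alder cycloaddition in which the nucleophilic CMe2 terminus of the diene bonds to the enone β-carbon; suprafacial addition makes ring A cis-fused and the diene adds anti to the isopropenyl group, which sets C5 (β-H) and C10 (β-Me), while the acid work-up unmasks the C3 ketone and leaves C8 as the equatorial α-methyl epimer.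

Step 4
Reactants: 7 cis-fused 3,9-diketone
Product: 9 cis-fused 3β-silyloxy 9-ketone, via lithium 3β-alkoxide 8 (not isolated)
Conditions: LiBH(s-Bu)3 (1.1 equiv), THF, −78 °C; then TBSOTf (1.5 equiv), −78 → 0 °C
Reagents that add atoms: tert-butyldimethylsilyl trifluoromethanesulfonate, CC(C)(C)[Si](C)(C)OS(=O)(=O)C(F)(F)F
Why: The bulky hydride reduces only the C3 ketone (C9 is flanked by a quaternary and a tertiary carbon) and attacks from the equatorial direction as with 5β-3-oxo steroids, giving the axial 3β alkoxide (cis to the C10 methyl and H-5), which is silylated in the same flask.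

Step 5
Reactants: 9 cis-fused 3β-silyloxy 9-ketone
Product: 11 cis-fused 7-en-9-one, via methoxy hydroperoxide 10 (not isolated)
Conditions: O3, MeOH/CH2Cl2, −78 °C; then Cu(OAc)2·H2O (2 equiv), FeSO4·7H2O (1.2 equiv), −78 °C → rt
Reagents that add atoms: none
Why: Dealkenylative desaturation: ozonolysis in methanol gives the α-methoxy hydroperoxide, divalent iron cleaves the O–O bond, β-scission expels methyl acetate, and divalent copper oxidises the C7 radical to the conjugated C7=C8 enone (as in the dihydrocarvone to 6-methylcyclohexenone precedent); the carvone stereocentre is consumed here.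

Step 6
Reactants: 11 cis-fused 7-en-9-one
Product: 12 5,7-dien-9-one
Conditions: chloranil (1.5 equiv), t-BuOH/xylene, reflux
Reagents that add atoms: none
Why: Quinone γ,δ-dehydrogenation through the extended dienol (the only one possible, since C10 is quaternary) removes the C5 hydride and gives the linear dienone, which erases the cis ring-fusion centre C5.

Step 7
Reactants: 12 5,7-dien-9-one
Product: 14 trans-fused 8α-methyl 9-ketone, via 8β-methyl epimer 13 (not isolated)
Conditions: H2 (5 atm), 10% Pd/C, EtOAc, rt; filter; then NaOMe (cat.), MeOH, rt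
Reagents that add atoms: none
Why: Heterogeneous hydrogenation delivers hydrogen to the face opposite the pseudo-axial C10 methyl, as in 4,4-dimethyl-5-ene octalins, setting H-5 α (trans fusion), and base epimerisation α to the ketone moves the C8 methyl to the equatorial α position.

Step 8
Reactants: 14 trans-fused 8α-methyl 9-ketone
Product: 15 C9 spiro-epoxide
Conditions: Me3S+ I− (2.0 equiv), n-BuLi (1.9 equiv), THF, −10 °C; then 14, → rt
Reagents that add atoms: trimethylsulfonium iodide, C[S+](C)C.[I-]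
Why: Corey–Chaykovsky epoxidation by the small sulfonium ylide, which tolerates the hindered ketone; the spiro configuration (axial CH2 drawn) is irrelevant because C9 is reset in steps 9 and 10.

Step 9
Reactants: 15 C9 spiro-epoxide
Product: 16 9β-carbaldehyde
Conditions: BF3·OEt2 (0.3 equiv), CH2Cl2, −78 → −30 °C
Reagents that add atoms: none
Why: Meinwald rearrangement (Lewis-acid epoxide opening to the tertiary cation and 1,2-hydride shift) gives the aldehyde; C9 is epimerisable and the equatorial 9β-formyl isomer is the stable one.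

Step 10
Reactants: 16 9β-carbaldehyde
Product: 17 trans-fused 9β-ethynyl decalin
Conditions: dimethyl (1-diazo-2-oxopropyl)phosphonate (1.5 equiv), K2CO3 (3 equiv), MeOH/THF, rt
Reagents that add atoms: dimethyl (1-diazo-2-oxopropyl)phosphonate, CC(=O)C(=[N+]=[N-])P(=O)(OC)OC
Why: Seyferth–Gilbert homologation with the Ohira–Bestmann reagent; K2CO3/MeOH equilibrates the aldehyde to the equatorial epimer before it reacts, so the alkyne fixes C9 with H α and the C2 chain β, trans to the 8α-methyl.

Step 11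
Reactants: 17 trans-fused 9β-ethynyl decalin; 9 cis-fused 3β-silyloxy 9-ketone
Product: 19 coupled propargylic alcohol, via lithium acetylide 18 (not isolated)
Conditions: n-BuLi (1.0 equiv), THF, −78 °C; LaCl3·2LiCl (0.3 equiv); then 9 (1.3 equiv), −78 → 0 °C; NH4Cl
Reagents that add atoms: none
Why: 1,2-Addition of the slim acetylide to the hindered C9 ketone forms the C9–C11 bond, with the lanthanum salt suppressing enolisation; the new carbinol centre (attack from the convex β face expected) is destroyed in step 13.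

Step 12
Reactants: 19 coupled propargylic alcohol
Product: 22 β-hydroxy ketone, via methoxy hydroperoxide 20 (not isolated), via TEMPO ether 21 (not isolated)
Conditions: O3, MeOH/CH2Cl2, −78 °C; then FeSO4·7H2O (1.2 equiv), TEMPO (1.5 equiv), −78 °C → rt; then Mg(O2CC6H4CO3H)2·6H2O (MMPP, 2.5 equiv), rt
Reagents that add atoms: TEMPO (2,2,6,6-tetramethylpiperidin-1-oxyl), CC1(C)CCCC(C)(C)N1[O]
Why: Oxodealkenylation: ozone attacks the 1,1-disubstituted alkene far faster than the hindered alkyne, divalent iron triggers β-scission of the methoxy hydroperoxide, TEMPO traps the C7 radical, and peracid N-oxidation with elimination turns the alkoxyamine into the C7 ketone.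

Step 13
Reactants: 22 β-hydroxy ketone
Product: 24 CNP0290352.1, via saturated hydroxy ketone 23 (not isolated)
Conditions: H2 (1 atm), 10% Pd/C, EtOAc, rt; filter; then 3 M HCl in MeOH/THF, 45 °C
Reagents that add atoms: none
Why: Hydrogenation saturates the alkyne to the C11–C12 ethylene linker; acid then dehydrates the tertiary β-hydroxy ketone to the conjugated tetrasubstituted C8=C9 enone (aldol-type β-elimination) and solvolyses both silyl ethers, without touching any remaining stereocentre.

**Compound list**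
1 | (S)-(+)-carvone, (5S)-2-methyl-5-(prop-1-en-2-yl)cyclohex-2-en-1-one | CC1=CC[C@H](C(C)=C)CC1=O | starting material
2 | lithium cross-conjugated dienolate of 1 (O–Li on C1, C1=C6, C2=C3) | [Li+].CC1=CC[C@H](C(C)=C)C=C1[O-] | intermediate
3 | trans-6-methylcarvone, (5S)-2,6-dimethyl-5-(prop-1-en-2-yl)cyclohex-2-en-1-one, 6-Me trans to isopropenyl | CC1=CC[C@H](C(C)=C)[C@@H](C)C1=O | intermediate
4 | 4-methylpent-1-en-3-one (isopropyl vinyl ketone) | C=CC(=O)C(C)C | starting material
5 | 3-(tert-butyldimethylsilyloxy)-4-methylpenta-1,3-diene | C=CC(O[Si](C)(C)C(C)(C)C)=C(C)C | intermediate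
6 | cycloadduct: cis-fused (5β-H, 10β-Me) 3-(TBSO)-4,4,8α,10-tetramethyl-7β-(prop-1-en-2-yl)octal-2-en-9-one | CC(C)(C)[Si](C)(C)OC1=CC[C@]2(C)C(=O)[C@H](C)[C@@H](C(C)=C)C[C@@H]2C1(C)C | intermediate
7 | cis-fused diketone: 4,4,8α,10β-tetramethyl-7β-(prop-1-en-2-yl)-5β-decalin-3,9-dione | O=C1CC[C@]2(C)C(=O)[C@H](C)[C@@H](C(C)=C)C[C@@H]2C1(C)C | intermediate
8 | lithium 3β-alkoxide of 7 (axial O, cis to C10-Me and H-5; 9-ketone intact) | [Li+].[O-][C@H]1CC[C@]2(C)C(=O)[C@H](C)[C@@H](C(C)=C)C[C@@H]2C1(C)C | intermediate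
9 | cis-fused ketone: 3β-(TBSO)-4,4,8α,10β-tetramethyl-7β-(prop-1-en-2-yl)-5β-decalin-9-one | CC(C)(C)[Si](C)(C)O[C@H]1CC[C@]2(C)C(=O)[C@H](C)[C@@H](C(C)=C)C[C@@H]2C1(C)C | intermediate
10 | α-methoxy hydroperoxide of 9 (C7 carries C(CH3)(OCH3)OOH) | CC(C)(C)[Si](C)(C)O[C@H]1CC[C@]2(C)C(=O)[C@H](C)[C@@H](C(C)(OC)OO)C[C@@H]2C1(C)C | intermediate
11 | cis-fused enone: 3β-(TBSO)-4,4,8,10β-tetramethyl-5β-octal-7-en-9-one | CC(C)(C)[Si](C)(C)O[C@H]1CC[C@]2(C)C(=O)C(C)=CC[C@@H]2C1(C)C | intermediate
12 | linear dienone: 3β-(TBSO)-4,4,8,10β-tetramethyl-5,7-dien-9-one | CC(C)(C)[Si](C)(C)O[C@H]1CC[C@]2(C)C(=O)C(C)=CC=C2C1(C)C | intermediate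
13 | trans-fused (5α-H) 3β-(TBSO)-4,4,8β,10β-tetramethyldecalin-9-one | C[C@]12CC[C@H](O[Si](C)(C)C(C)(C)C)C(C)(C)[C@@H]1CC[C@H](C)C2=O | intermediate
14 | trans-fused (5α-H) 3β-(TBSO)-4,4,8α,10β-tetramethyldecalin-9-one | C[C@]12CC[C@H](O[Si](C)(C)C(C)(C)C)C(C)(C)[C@@H]1CC[C@@H](C)C2=O | intermediate
15 | spiro-epoxide of 14 at C9 (CH2 α, O β) | C[C@]12CC[C@H](O[Si](C)(C)C(C)(C)C)C(C)(C)[C@@H]1CC[C@@H](C)[C@@]23CO3 | intermediate
16 | 3β-(TBSO)-4,4,8α,10β-tetramethyl-5α-decalin-9β-carbaldehyde (9α-H) | C[C@]12CC[C@H](O[Si](C)(C)C(C)(C)C)C(C)(C)[C@@H]1CC[C@@H](C)[C@@H]2C=O | intermediate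
17 | 9β-ethynyl-3β-(TBSO)-4,4,8α,10β-tetramethyl-5α-decalin | C[C@]12CC[C@H](O[Si](C)(C)C(C)(C)C)C(C)(C)[C@@H]1CC[C@@H](C)[C@@H]2C#C | intermediate
18 | lithium acetylide of 17 | [Li+].C[C@]12CC[C@H](O[Si](C)(C)C(C)(C)C)C(C)(C)[C@@H]1CC[C@@H](C)[C@@H]2C#[C-] | intermediate
19 | coupled propargylic alcohol: 9 with C9 turned into C(OH)–C≡C–C9' of 17 (alkynyl β, OH α drawn) | CC(C)(C)[Si](C)(C)O[C@H]1CC[C@]2(C)[C@@](O)(C#C[C@H]3[C@H](C)CC[C@H]4C(C)(C)[C@@H](O[Si](C)(C)C(C)(C)C)CC[C@]34C)[C@H](C)[C@@H](C(C)=C)C[C@@H]2C1(C)C | intermediate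
20 | α-methoxy hydroperoxide of 19 (C7 carries C(CH3)(OCH3)OOH) | CC(C)(C)[Si](C)(C)O[C@H]1CC[C@]2(C)[C@@](O)(C#C[C@H]3[C@H](C)CC[C@H]4C(C)(C)[C@@H](O[Si](C)(C)C(C)(C)C)CC[C@]34C)[C@H](C)[C@@H](C(C)(OC)OO)C[C@@H]2C1(C)C | intermediate
21 | C7 alkoxyamine (O-bound 2,2,6,6-tetramethylpiperidin-1-yl) of the dealkenylated skeleton | CC(C)(C)[Si](C)(C)O[C@H]1CC[C@]2(C)[C@@](O)(C#C[C@H]3[C@H](C)CC[C@H]4C(C)(C)[C@@H](O[Si](C)(C)C(C)(C)C)CC[C@]34C)[C@H](C)C(ON5C(C)(C)CCCC5(C)C)C[C@@H]2C1(C)C | intermediate
22 | β-hydroxy ketone: 9-hydroxy-7-oxo cis-decalin joined through C≡C to the trans decalin, both 3-OTBS | CC(C)(C)[Si](C)(C)O[C@H]1CC[C@]2(C)[C@@](O)(C#C[C@H]3[C@H](C)CC[C@H]4C(C)(C)[C@@H](O[Si](C)(C)C(C)(C)C)CC[C@]34C)[C@H](C)C(=O)C[C@@H]2C1(C)C | intermediate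
23 | saturated β-hydroxy ketone (CH2CH2 linker), both 3-OTBS | CC(C)(C)[Si](C)(C)O[C@H]1CC[C@]2(C)[C@@](O)(CC[C@H]3[C@H](C)CC[C@H]4C(C)(C)[C@@H](O[Si](C)(C)C(C)(C)C)CC[C@]34C)[C@H](C)C(=O)C[C@@H]2C1(C)C | intermediate
24 | CNP0290352.1: cis-fused 3β-hydroxy-8-en-7-one decalin linked C9–CH2CH2–C9' to the trans-fused 3'β-hydroxy-8'α-methyl decalin | CC1=C(CC[C@H]2[C@H](C)CC[C@H]3C(C)(C)[C@@H](O)CC[C@]23C)[C@@]2(C)CC[C@H](O)C(C)(C)[C@H]2CC1=O | target

**Step count and risks**
Total steps: 13. Longest linear sequence: 12 (steps 1 and 3–13; step 2 is a one-step side branch).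

Most likely to fail:

Step 3. The diene carries a Z-methyl at its reacting terminus and reaches the s-cis geometry poorly, so the cycloaddition may stall or stop after the first C–C bond. Fallback: setting out again from 3 and 5, build ring A by two ionic bond formations. A TiCl4-mediated Mukaiyama–Michael addition (CH2Cl2, −78 °C, aqueous work-up) gives the ring-opened vinyl ketone 2,6-dimethyl-3-(2-methyl-3-oxopent-4-en-2-yl)-5-(prop-1-en-2-yl)cyclohexan-1-one F1, formed anti to the isopropenyl group. KOtBu (0.3 equiv) in t-BuOH/THF at 0 °C then closes ring A by intramolecular Michael addition of the C10 enolate. This comes back to the route at 7; the cis fusion must be confirmed by NOE.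

Step 6. The hydride to be removed sits on C5 between two quaternary carbons and must become pseudo-axial, so the quinone dehydrogenation may be slow. Fallback: setting out from 11, form the extended silyl dienol ether of 11 F2 (TBSOTf, Et3N, CH2Cl2; only the C6 hydrogens can be removed). Brominate it at C6 with NBS (THF, −78 °C) to the 6-bromo enone F3, and eliminate HBr with Li2CO3/LiBr in DMF at 120 °C. This comes back to the route at 12.

Step 11. Both faces of the C9 ketone of 9 are hindered (ring A under the α face, the C10 methyl on the β face) and C8–H enolisation can compete with addition. Fallback: setting out from 11 and 18, add the acetylide to the enone carbonyl, which has no α-hydrogen and no C7 substituent, to give the tertiary alkynyl allylic alcohol F4. Oxidative 1,3-transposition with C5H5NH[CrO3Cl] (CH2Cl2, rt; [3,3]-shift of the chromate ester, then oxidation) gives the bis-silyl enynone F5. Hydrogenate the triple bond (H2, 10% Pd/C, EtOAc) to the 3,3'-bis-TBS ether of the target F6, then remove the silyl groups with 3 M HCl in MeOH/THF. This comes back to the route at 24.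

**Further compounds**
F1 | step 3 | 2,6-dimethyl-3-(2-methyl-3-oxopent-4-en-2-yl)-5-(prop-1-en-2-yl)cyclohexan-1-one (side chain anti to isopropenyl) | C=CC(=O)C(C)(C)[C@H]1C[C@H](C(C)=C)[C@@H](C)C(=O)C1C
F2 | step 6 | extended silyl dienol ether of 11 (3β,9-bis(TBSO)-6,8-diene) | CC(C)(C)[Si](C)(C)O[C@H]1CC[C@]2(C)C(O[Si](C)(C)C(C)(C)C)=C(C)C=C[C@@H]2C1(C)C
F3 | step 6 | 6-bromo derivative of enone 11 | CC(C)(C)[Si](C)(C)O[C@H]1CC[C@]2(C)C(=O)C(C)=CC(Br)[C@@H]2C1(C)C
F4 | step 11 | tertiary alcohol from 11 and 18 (9-alkynyl-7-en-9-ol) | CC(C)(C)[Si](C)(C)O[C@H]1CC[C@]2(C)C(O)(C#C[C@H]3[C@H](C)CC[C@H]4C(C)(C)[C@@H](O[Si](C)(C)C(C)(C)C)CC[C@]34C)C(C)=CC[C@@H]2C1(C)C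
F5 | step 11 | bis-silyl enynone (8-en-7-one with C9–C≡C–C9') | CC(C)(C)[Si](C)(C)O[C@H]1CC[C@]2(C)C(C#C[C@H]3[C@H](C)CC[C@H]4C(C)(C)[C@@H](O[Si](C)(C)C(C)(C)C)CC[C@]34C)=C(C)C(=O)C[C@@H]2C1(C)C
F6 | step 11 | 3,3'-bis-TBS ether of 24 | CC(C)(C)[Si](C)(C)O[C@H]1CC[C@]2(C)C(CC[C@H]3[C@H](C)CC[C@H]4C(C)(C)[C@@H](O[Si](C)(C)C(C)(C)C)CC[C@]34C)=C(C)C(=O)C[C@@H]2C1(C)C
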